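**Assumption.** The SMILES gives no descriptor for the biaryl axis, so DMGF is taken as the racemic pair of atropisomers.

**Locants.** Unit 1 is the flavone joined through C6 (its ring B carries single primes). Unit 2 is the flavone joined through C8'' (double primes; its ring B carries triple primes).

**Numbering used throughout.** 1 and 2 are the starting materials, 3 a β-diketone (not isolated), 4 the monomer with free 5-OH, 5 its 5-O-methyl ether, 6 the aryllead triacetate made from 5, 7 and 8 transient species of the key step, 9 the protected biflavone, 10 DMGF.

## Analysis of the target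

DMGF is a biflavone built from two identical 5,4'-dihydroxy-7-methoxyflavone units (phloroglucinol-type ring A, 4-pyranone ring C, 4-hydroxyphenyl ring B) that are joined by a single C–C bond from C6 of ring A of unit 1 to C8'' of ring A of unit 2. There is no stereocentre; the only stereogenic element is this axis, which carries four ortho substituents (5-OH and 7-OMe on one ring, 7''-OMe and the ring oxygen O1'' on the other). The sensitive groups are four phenols (two chelated 5-OH, two 4'-OH conjugated with the pyranone), two aryl methyl ethers that must survive the end game, and two vinylogous-ester pyranones that open in hot alkali or hot mineral acid and can reclose on the other peri oxygen (Wessely–Moser isomerization, which would scramble 6- and 8-linkage). The difficulty lies in the central bond alone: both of its carbons sit between two oxygen substituents, so each is the nucleophilic 2-position of a phloroglucinol and the bond joins two carbons of the same donor polarity. Each ring A also offers two such CH sites (C6 and C8), so three constitutional dimers (6,6'', 6,8'' and 8,8'') compete. The feature on which the route is built is the different environment of the two bonded carbons. In unit 1 the bond sits at C6, the only hydrogen-bearing carbon ortho to the 5-hydroxyl (the other ortho carbon is the ring-fusion carbon C4a). In unit 2 it sits at C8'', which is para to O5'', ortho to the 7''-OMe and ortho to the unsubstituted O1'', and is the least hindered CH of a 5,7-dialkoxyflavone. Because both halves are the same monomer, addressing these two C–H bonds directly reduces the whole synthesis to one monomer and one biaryl union.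

## Retrosynthetic reasoning

**10 from 9.** Only O–C bonds of protecting groups are cut: two benzyl ethers (O4', O4''') and one methyl ether (O5''). The benzyl groups are there because free ring B phenols would compete in the key step. The 5''-methyl is there because unit 2 must not present a phenol of its own. A boron Lewis acid removes all three in one operation, the 5''-methyl through chelation with C4''=O, while the 7- and 7''-methyl ethers stay.

**9 from 4 and 6 (key disconnection).** The C6–C8'' bond is cut, the only bond of 9 that is not already present in the monomer. Cutting here, at the flavone stage, means that no ring has to be built after the hindered axis exists and that both halves come from one compound. The polarity problem (two donor carbons) is solved by placing tetravalent lead on C8'', which turns that carbon into an aryl cation equivalent. The regiochemical problem is solved by the 5-hydroxyl of 4: lead binds to O5 (species 7) and can hand its aryl group only to an ortho carbon, and C6 is the only ortho CH. The resulting dienone 8 tautomerizes to 9. Phenol 4 is not functionalized at C6 beforehand. A free one-electron oxidant acting on 4 alone was not chosen, because a phenoxyl radical of 4 carries spin at both C6 and C8 and would give all three dimers.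

**6 from 5.** The C8–Pb bond is cut back to a C–H bond. Electrophilic plumbation is expected at C8 of 5 because this carbon is activated by three oxygen substituents and is unhindered, whereas C6 is buttressed by both methoxyls. Taken with the key step, this makes the union a formal dehydrogenative C–H/C–H cross-coupling carried out in two controlled stages.

**5 from 4.** One O–CH3 bond is cut. The same monomer thus serves as the phenol partner (4) and, after O-methylation, as the arene partner (5), so the two coupling partners differ by one step.

**4 from 1 and 2.** Ring C is opened at O1–C2 and at C3–C(aroyl), through β-diketone 3. Ketone 1 is symmetric, so either hydroxyl of 3 closes to the same flavone, and the 7-OMe and 4'-O-benzyl groups are bought with the starting materials.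

## Alternatives that were turned down

**Alternative 1: cross-coupling of two prefunctionalized flavones (the textbook route).** The same C6–C8'' bond is formed by Suzuki–Miyaura coupling of 6-iodide A1 with 8-boronic acid A2 to give the fully protected biflavone A3, followed by deprotection. It was turned down on step economy and mechanism. Marking the two carbons costs four operations (6-iodination of 4, O-methylation, 8-iodination of 5, borylation) against one plumbation. The coupling is a tetra-ortho-substituted case in which the di-ortho-oxygenated boronic acid A2 is prone to protodeboronation in aqueous base while transmetalation and reductive elimination are slow. It remains the safest known chemistry and is kept, in a slightly shorter form, as the fallback for the key step.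

**Alternative 2: biaryl first, both rings C afterwards.** Oxidative homodimerization of ketone 1, whose two free ring positions are equivalent by symmetry, would give the single dimer A4. Double aroylation, Baker–Venkataraman rearrangement and cyclodehydration would then build both pyranones. It was turned down because A4 is C2-symmetric and each ketone is flanked by two hydroxyls. The target needs closure onto the hydroxyl para to the axis in one half and onto the hydroxyl ortho to the axis in the other half, and nothing in A4 distinguishes the halves. The 8,8''-isomer A5 and the 6,6''-isomer A6 would therefore form beside the wanted compound, with the less hindered closure favouring A6. Making the halves different beforehand gives up the symmetry, brings back two prefunctionalized partners and puts two annulations after the hindered axis.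

**Alternative 3: ring A of unit 2 built by benzannulation.** A Danheiser benzannulation of the flavonyl ynol ether A7 with a 3-alkoxyvinylketene (from a cyclobutenone or a diazo enone) would give phenol A8. The aryl-bearing alkyne carbon would become C8'', flanked by the new hydroxyl (future O1'') and the methoxyl, so the ring construction sets the pattern. It was turned down on step economy and on selectivity after the key step:
- A7 itself needs 6-iodination and installation of the alkynyl ether, so C6 is prefunctionalized anyway.
- A8 still lacks C4'', ring C and ring B of unit 2, which means at least six further steps.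
- The first of these, an ortho-acylation, has two open positions on the new ring (between OH and OEt, needed; between OMe and OEt, competing).
- The target is a dimer of one monomer, and building half of it atom by atom discards that.

Key step: step 4

## Route

**Step 1**
Reactants: 1 1-(2,6-dihydroxy-4-methoxyphenyl)ethan-1-one; 2 4-(benzyloxy)benzoyl chloride
Product: 4 2-[4-(benzyloxy)phenyl]-5-hydroxy-7-methoxy-4H-chromen-4-one, via β-diketone 3 (not isolated)
Conditions: LiN(SiMe3)2 (4.5 equiv), THF, −78 to −10 °C; 2, −78 °C to rt; aq. HCl; crude 3 in AcOH, cat. H2SO4, 95 °C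
Reagents that add atoms: none
Why: Polyanion C-aroylation followed by acid cyclodehydration (one-flask variant of the Baker–Venkataraman flavone synthesis): the trilithio derivative of 1 is acylated by 2 at the enolate carbon to give 3, whose two hydroxyls are equivalent by symmetry, so only one flavone can form; the aryl benzyl ether tolerates the amide base and the short acid treatment.

**Step 2**
Reactants: 4 2-[4-(benzyloxy)phenyl]-5-hydroxy-7-methoxy-4H-chromen-4-one
Product: 5 2-[4-(benzyloxy)phenyl]-5,7-dimethoxy-4H-chromen-4-one
Conditions: Me2SO4, K2CO3, acetone, reflux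
Reagents that add atoms: dimethyl sulfate, COS(=O)(=O)OC
Why: Williamson O-methylation; the hydrogen-bonded 5-OH is the only acidic site and is alkylated under forcing but standard conditions, which removes the phenol of the future unit 2 and turns its ring A into a 5,7-dialkoxy arene.

**Step 3**
Reactants: 5 2-[4-(benzyloxy)phenyl]-5,7-dimethoxy-4H-chromen-4-one
Product: 6 {2-[4-(benzyloxy)phenyl]-5,7-dimethoxy-4-oxo-4H-chromen-8-yl}lead triacetate
Conditions: Pb(OAc)4 (1.05 equiv), Cl2CHCO2H, CHCl3, rt, dark; water wash; AcOH, CHCl3; precipitation with hexane
Reagents that add atoms: lead tetraacetate, CC(=O)O[Pb](OC(C)=O)(OC(C)=O)OC(C)=O; acetic acid, CC(=O)O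
Why: Electrophilic aromatic plumbation, the reaction that converts di- and trialkoxybenzenes into aryllead triacetates; C8 is ortho to OMe-7 and O1 and para to OMe-5 and is unhindered, whereas C6 is buttressed by the methyl groups of both methoxyls (the 5-OMe is turned toward C6 by the peri carbonyl) and C3 is a much weaker nucleophile than the trioxygenated ring A; carboxylate ligands scrambled by the haloacid are reset to acetate by the acetic acid treatment.

**Step 4**
Reactants: 4 2-[4-(benzyloxy)phenyl]-5-hydroxy-7-methoxy-4H-chromen-4-one; 6 {2-[4-(benzyloxy)phenyl]-5,7-dimethoxy-4-oxo-4H-chromen-8-yl}lead triacetate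
Product: 9 4',4'''-bis(benzyloxy)-5-hydroxy-5'',7,7''-trimethoxy-6,8''-biflavone (racemic axis), via aryl(aryloxy)lead diacetate 7 (not isolated), via cyclohexadienone tautomer 8 (not isolated)
Conditions: 6 (1.3 equiv), pyridine (4 equiv), CHCl3, 40 to 60 °C, dark
Reagents that add atoms: none
Why: This is a Pinhey arylation, the ligand coupling by which aryllead triacetates arylate phenols at the ortho carbon; the closest known cases are the couplings of 2,4,6-trimethoxyphenyllead triacetate with 3,5-dialkoxyphenols and with 2,6-disubstituted phenols. Pyridine-assisted exchange of one acetate on tetravalent lead for the O5 phenoxide of 4 gives 7; the C8'' aryl group then migrates from lead to the ortho carbon C6 in an intramolecular ligand coupling that expels Pb(OAc)2 and gives dienone 8, which enolizes to the phenol 9. No ring is closed and no stereocentre survives (C6 of 8 is transient); the tetra-ortho-substituted C6–C8'' axis is formed as the racemate. The step needs C- over O-arylation, C6 over C8 and C4a within 4, and no reaction of unit 2 with itself. Because the aryl group is delivered from oxygen-bound lead, only carbons ortho to O5 can be reached, which rules out C8 (para); of the two ortho carbons, C4a is a ring-fusion carbon bearing the acyl group, where attack would build a congested quaternary centre in a dienone that cannot rearomatize, so C6 is taken. The benzyl ethers remove the ring B phenols and the 5''-OMe removes the phenol of unit 2, so the mixture holds exactly one phenolic oxygen, and product 9 has no ortho CH left for a second arylation. Two ortho oxygen substituents on the lead-bearing ring are tolerated in this manifold, and the mechanism builds even quaternary centres, which suits the four ortho substituents of this bond. The main uncertainty is the low nucleophilicity of the chelated 5-OH.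

**Step 5**
Reactants: 9 4',4'''-bis(benzyloxy)-5-hydroxy-5'',7,7''-trimethoxy-6,8''-biflavone
Product: 10 DMGF, 5,5'',4',4'''-tetrahydroxy-7,7''-dimethoxy-6,8''-biflavone (racemic axis)
Conditions: BCl3 (10 equiv), C6HMe5 (6 equiv), CH2Cl2, −78 °C to rt; MeOH, then aq. HCl
Reagents that add atoms: none
Why: Lewis acid ether cleavage: BCl3 removes both benzyl groups at low temperature while pentamethylbenzene traps the benzyl cation, and on warming it cleaves the 5''-methyl ether through the six-membered boron chelate with C4''=O; the 7- and 7''-methyl ethers lack this chelation and are not attacked by BCl3 at or below room temperature, and the axis is untouched.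

## Compound list

1 | 1-(2,6-dihydroxy-4-methoxyphenyl)ethan-1-one (2',6'-dihydroxy-4'-methoxyacetophenone) | CC(=O)c1c(O)cc(OC)cc1O | starting material
2 | 4-(benzyloxy)benzoyl chloride | O=C(Cl)c1ccc(OCc2ccccc2)cc1 | starting material
3 | 1-[4-(benzyloxy)phenyl]-3-(2,6-dihydroxy-4-methoxyphenyl)propane-1,3-dione (formed in step 1, not isolated) | COc1cc(O)c(C(=O)CC(=O)c2ccc(OCc3ccccc3)cc2)c(O)c1 | intermediate
4 | 2-[4-(benzyloxy)phenyl]-5-hydroxy-7-methoxy-4H-chromen-4-one | COc1cc(O)c2c(=O)cc(-c3ccc(OCc4ccccc4)cc3)oc2c1 | intermediate
5 | 2-[4-(benzyloxy)phenyl]-5,7-dimethoxy-4H-chromen-4-one | COc1cc(OC)c2c(=O)cc(-c3ccc(OCc4ccccc4)cc3)oc2c1 | intermediate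
6 | {2-[4-(benzyloxy)phenyl]-5,7-dimethoxy-4-oxo-4H-chromen-8-yl}lead triacetate | CC(=O)O[Pb](OC(C)=O)(OC(C)=O)c1c(OC)cc(OC)c2c(=O)cc(-c3ccc(OCc4ccccc4)cc3)oc12 | intermediate
7 | aryl(aryloxy)lead diacetate: lead bearing the C8 aryl group of 6, the O5 phenoxide of 4 and two acetates (formed in step 4, not isolated) | CC(=O)O[Pb](OC(C)=O)(Oc1cc(OC)cc2oc(-c3ccc(OCc4ccccc4)cc3)cc(=O)c12)c1c(OC)cc(OC)c2c(=O)cc(-c3ccc(OCc4ccccc4)cc3)oc12 | intermediate
8 | 2-[4-(benzyloxy)phenyl]-6-{2-[4-(benzyloxy)phenyl]-5,7-dimethoxy-4-oxo-4H-chromen-8-yl}-7-methoxy-4H-chromene-4,5(6H)-dione, the dienone tautomer of 9, configuration at C6 not controlled (formed in step 4, not isolated) | COC1=CC2=C(C(=O)C1c1c(OC)cc(OC)c3c(=O)cc(-c4ccc(OCc5ccccc5)cc4)oc13)C(=O)C=C(c1ccc(OCc3ccccc3)cc1)O2 | intermediate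
9 | 4',4'''-bis(benzyloxy)-5-hydroxy-5'',7,7''-trimethoxy-6,8''-biflavone, racemic axis | COc1cc2oc(-c3ccc(OCc4ccccc4)cc3)cc(=O)c2c(O)c1-c1c(OC)cc(OC)c2c(=O)cc(-c3ccc(OCc4ccccc4)cc3)oc12 | intermediate
10 | DMGF, 5,5'',4',4'''-tetrahydroxy-7,7''-dimethoxy-6,8''-biflavone, racemic axis | COc1cc2oc(-c3ccc(O)cc3)cc(=O)c2c(O)c1-c1c(OC)cc(O)c2c(=O)cc(-c3ccc(O)cc3)oc12 | target

## Step count and risks

Total step count: 5. Longest linear sequence: 5 steps (1 to 4 to 5 to 6 to 9 to 10); compound 4 enters twice, in step 2 and in step 4.

**Step 4 (key step).** The most likely failure is a slow ligand exchange and coupling. The 5-hydroxyl is locked in a hydrogen bond to C4=O and its phenoxide is a weak donor, and chelation of lead by O5 and O4 holds the metal on the C4a side, away from C6. Protodeplumbation of 6 by the phenol and the liberated acetic acid could then outrun the coupling. A change of conditions within the same approach is the preformed lithium phenoxide of 4 with an amine promoter in toluene.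

The fallback changes the approach to a Suzuki–Miyaura coupling of two marked halves. It sets out from 4 and 5 and comes back at 9:
- 4 is iodinated ortho to the free hydroxyl (benzyltrimethylammonium dichloroiodate, CaCO3, CH2Cl2/MeOH, rt) to give 2-[4-(benzyloxy)phenyl]-5-hydroxy-6-iodo-7-methoxy-4H-chromen-4-one F1.
- 5 is iodinated at C8 (N-iodosuccinimide, CF3CO2H, MeCN) to give 2-[4-(benzyloxy)phenyl]-8-iodo-5,7-dimethoxy-4H-chromen-4-one F2.
- Miyaura borylation of F2 (B2pin2, PdCl2(dppf), KOAc, dioxane, 90 °C) gives 2-[4-(benzyloxy)phenyl]-5,7-dimethoxy-8-(4,4,5,5-tetramethyl-1,3,2-dioxaborolan-2-yl)-4H-chromen-4-one F3.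
- F1 and F3 are coupled (Pd(OAc)2, SPhos, K3PO4, toluene/water, 100 °C) to give 9.

**Step 3.** The plumbation may fail through insufficient electrophilic reactivity at C8 of the acyl-bearing ring, or through acidolysis of the new C–Pb bond under the haloacid conditions; oxidation or attack at C3 are lesser concerns. The fallback fixes the site by ipso substitution, sets out from 5 and comes back at 6:
- Bromination (N-bromosuccinimide, DMF, 0 °C to rt) should give 2-[4-(benzyloxy)phenyl]-8-bromo-5,7-dimethoxy-4H-chromen-4-one F4.
- Stannylation ((Bu3Sn)2, Pd(PPh3)4, toluene, 110 °C) should give 2-[4-(benzyloxy)phenyl]-5,7-dimethoxy-8-(tributylstannyl)-4H-chromen-4-one F5.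
- Tin–lead exchange (Pb(OAc)4, cat. Hg(OAc)2, CHCl3, 40 °C) should give 6.

**Step 5.** Possible failures are incomplete cleavage of the hindered 5''-methyl ether, slow loss of a 7-methyl ether on long exposure to excess BCl3, or Friedel–Crafts benzylation of the free ring A positions if the scavenger is outcompeted. The fallback separates the two kinds of cleavage, sets out from 9 and comes back at 10:
- Hydrogenolysis (H2, Pd/C, THF/MeOH, rt) should give 5,4',4'''-trihydroxy-5'',7,7''-trimethoxy-6,8''-biflavone F6.
- Chelation-controlled demethylation of the single ether peri to a carbonyl (MgI2 etherate, THF/toluene, 80 °C) should then give 10.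

## Further compounds

F1 | step 4 | 2-[4-(benzyloxy)phenyl]-5-hydroxy-6-iodo-7-methoxy-4H-chromen-4-one | COc1cc2oc(-c3ccc(OCc4ccccc4)cc3)cc(=O)c2c(O)c1I
F2 | step 4 | 2-[4-(benzyloxy)phenyl]-8-iodo-5,7-dimethoxy-4H-chromen-4-one | COc1cc(OC)c2c(=O)cc(-c3ccc(OCc4ccccc4)cc3)oc2c1I
F3 | step 4 | 2-[4-(benzyloxy)phenyl]-5,7-dimethoxy-8-(4,4,5,5-tetramethyl-1,3,2-dioxaborolan-2-yl)-4H-chromen-4-one | COc1cc(OC)c2c(=O)cc(-c3ccc(OCc4ccccc4)cc3)oc2c1B1OC(C)(C)C(C)(C)O1
F4 | step 3 | 2-[4-(benzyloxy)phenyl]-8-bromo-5,7-dimethoxy-4H-chromen-4-one | COc1cc(OC)c2c(=O)cc(-c3ccc(OCc4ccccc4)cc3)oc2c1Br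
F5 | step 3 | 2-[4-(benzyloxy)phenyl]-5,7-dimethoxy-8-(tributylstannyl)-4H-chromen-4-one | CCCC[Sn](CCCC)(CCCC)c1c(OC)cc(OC)c2c(=O)cc(-c3ccc(OCc4ccccc4)cc3)oc12
F6 | step 5 | 5,4',4'''-trihydroxy-5'',7,7''-trimethoxy-6,8''-biflavone | COc1cc2oc(-c3ccc(O)cc3)cc(=O)c2c(O)c1-c1c(OC)cc(OC)c2c(=O)cc(-c3ccc(O)cc3)oc12
A1 | alternative 1 | 2-[4-(benzyloxy)phenyl]-6-iodo-5,7-dimethoxy-4H-chromen-4-one | COc1cc2oc(-c3ccc(OCc4ccccc4)cc3)cc(=O)c2c(OC)c1I
A2 | alternative 1 | {2-[4-(benzyloxy)phenyl]-5,7-dimethoxy-4-oxo-4H-chromen-8-yl}boronic acid | COc1cc(OC)c2c(=O)cc(-c3ccc(OCc4ccccc4)cc3)oc2c1B(O)O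
A3 | alternative 1 | 4',4'''-bis(benzyloxy)-5,5'',7,7''-tetramethoxy-6,8''-biflavone | COc1cc2oc(-c3ccc(OCc4ccccc4)cc3)cc(=O)c2c(OC)c1-c1c(OC)cc(OC)c2c(=O)cc(-c3ccc(OCc4ccccc4)cc3)oc12
A4 | alternative 2 | 1,1'-(2,2',4,4'-tetrahydroxy-6,6'-dimethoxy-[1,1'-biphenyl]-3,3'-diyl)bis(ethan-1-one) | CC(=O)c1c(O)cc(OC)c(c1O)-c1c(OC)cc(O)c(C(C)=O)c1O
A5 | alternative 2 | 4',4'''-bis(benzyloxy)-5,5''-dihydroxy-7,7''-dimethoxy-8,8''-biflavone | COc1cc(O)c2c(=O)cc(-c3ccc(OCc4ccccc4)cc3)oc2c1-c1c(OC)cc(O)c2c(=O)cc(-c3ccc(OCc4ccccc4)cc3)oc12
A6 | alternative 2 | 4',4'''-bis(benzyloxy)-5,5''-dihydroxy-7,7''-dimethoxy-6,6''-biflavone | COc1cc2oc(-c3ccc(OCc4ccccc4)cc3)cc(=O)c2c(O)c1-c1c(OC)cc2oc(-c3ccc(OCc4ccccc4)cc3)cc(=O)c2c1O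
A7 | alternative 3 | 2-[4-(benzyloxy)phenyl]-5,7-dimethoxy-6-(methoxyethynyl)-4H-chromen-4-one | COC#Cc1c(OC)cc2oc(-c3ccc(OCc4ccccc4)cc3)cc(=O)c2c1OC
A8 | alternative 3 | 2-[4-(benzyloxy)phenyl]-6-(4-ethoxy-2-hydroxy-6-methoxyphenyl)-5,7-dimethoxy-4H-chromen-4-one | CCOc1cc(O)c(c(OC)c1)-c1c(OC)cc2oc(-c3ccc(OCc4ccccc4)cc3)cc(=O)c2c1OC
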